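**Retrosynthetic overview**
1. Target 19 ⇐ 18 (desilylation) ⇐ aryl ester 16. The bond between the ketone carbon C1 and the benzene carbon C1′ is made by an anionic Fries shift (1,3 O→C acyl migration). The enabling feature is the hydroxyl oxygen on C2′ of the benzene ring (ring B), ortho to the carbon that carries the ketone. It serves as the ester tether and stays in the target as the ortho phenol.
2. 16 ⇐ acid 13 + bromophenol 15 (from 4-bromoresorcinol). The bromine marks the ring carbon that receives the acyl group.
3. 13 ⇐ malonate 11 ⇐ allylic carbonate 9 + dimethyl malonate. An iridium-catalysed asymmetric allylic alkylation sets the quaternary C3 together with its vinyl group.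
4. 9 ⇐ furan alcohol 8 ⇐ butenolide 6 ⇐ allylic bromide 3 (from geranyl acetate) + silyloxyfuran 5.
5. Rings: ring B is bought intact. Ring A (furan) is bought as a butenolide and becomes aromatic in step 5. The key step closes no lasting ring.

Key step: step 12

Assumption: geranyl acetate, 3-methyl-2(5H)-furanone, dimethyl malonate and 4-bromoresorcinol are taken as commercial. In step 7 the ligand antipode that delivers (S)-11 is used; which antipode that is has to be fixed on a model carbonate first.

**Step 1**
Reactants: 1 geranyl acetate, (2E)-3,7-dimethylocta-2,6-dien-1-yl acetate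
Product: 2 (2E,6E)-8-hydroxy-3,7-dimethylocta-2,6-dien-1-yl acetate
Conditions: SeO2 (cat.), t-BuOOH, salicylic acid (cat.), CH2Cl2, 0 °C to rt
Reagents that add atoms: selenium dioxide, O=[Se]=O (transfers the oxygen atom, catalytic); tert-butyl hydroperoxide, CC(C)(C)OO (terminal oxygen source)
Why: Riley allylic oxidation (ene reaction, then [2,3]-sigmatropic shift) should hydroxylate the (E)-methyl group of the electron-rich terminal alkene selectively, because the C2=C3 alkene is deactivated by the allylic acetate.

**Step 2**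
Reactants: 2 (2E,6E)-8-hydroxy-3,7-dimethylocta-2,6-dien-1-yl acetate
Product: 3 (2E,6E)-8-bromo-3,7-dimethylocta-2,6-dien-1-yl acetate
Conditions: CBr4, PPh3, CH2Cl2, 0 °C
Reagents that add atoms: carbon tetrabromide, BrC(Br)(Br)Br
Why: Appel bromination of a primary allylic alcohol should proceed by SN2 displacement of the oxyphosphonium group without allylic transposition or loss of alkene geometry.

**Step 3**
Reactants: 4 3-methyl-2(5H)-furanone
Product: 5 3-methyl-2-(trimethylsilyloxy)furan
Conditions: Me3SiCl, Et3N, Et2O, 0 °C to rt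
Reagents that add atoms: chlorotrimethylsilane, C[Si](C)(C)Cl
Why: Soft enolisation and O-silylation of the butenolide (silyl dienol ether formation) is driven by the aromaticity of the 2-silyloxyfuran that forms.

**Step 4**
Reactants: 3 (2E,6E)-8-bromo-3,7-dimethylocta-2,6-dien-1-yl acetate; 5 3-methyl-2-(trimethylsilyloxy)furan
Product: 6 (2E,6E)-3,7-dimethyl-8-(4-methyl-5-oxo-2,5-dihydrofuran-2-yl)octa-2,6-dien-1-yl acetate (racemic at the ring carbon)
Conditions: AgOCOCF3, CH2Cl2, −78 °C to rt, dark
Reagents that add atoms: none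
Why: In this silver-assisted vinylogous (Mukaiyama-type) alkylation the silver salt ionises the allylic bromide and the silyloxyfuran should attack through its C5 at the less hindered primary allyl terminus; the new ring stereocenter forms without control and is erased in step 5.

**Step 5**
Reactants: 6 (2E,6E)-3,7-dimethyl-8-(4-methyl-5-oxo-2,5-dihydrofuran-2-yl)octa-2,6-dien-1-yl acetate
Product: 8 (2E,6E)-3,7-dimethyl-8-(4-methylfuran-2-yl)octa-2,6-dien-1-ol, via lactol 7 (not isolated)
Conditions: i-Bu2AlH (excess), CH2Cl2, −78 to −40 °C; then cold dilute aq. HCl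
Reagents that add atoms: none
Why: Hydride reduction of the butenolide to the lactol, then acid-promoted 1,4-dehydration (reductive aromatisation), should give the 2,4-disubstituted furan with defined regiochemistry, and the same reagent cleaves the acetate reductively.

**Step 6**
Reactants: 8 (2E,6E)-3,7-dimethyl-8-(4-methylfuran-2-yl)octa-2,6-dien-1-ol
Product: 9 (2E,6E)-3,7-dimethyl-8-(4-methylfuran-2-yl)octa-2,6-dien-1-yl methyl carbonate
Conditions: ClCO2Me, pyridine, CH2Cl2, 0 °C
Reagents that add atoms: methyl chloroformate, COC(=O)Cl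
Why: O-Acylation of the primary allylic alcohol under basic conditions (carbonate formation) leaves the acid-sensitive furan and both alkenes untouched.

**Step 7**
Reactants: 9 (2E,6E)-3,7-dimethyl-8-(4-methylfuran-2-yl)octa-2,6-dien-1-yl methyl carbonate; 10 dimethyl malonate
Product: 11 dimethyl 2-[(3S,6E)-3,7-dimethyl-8-(4-methylfuran-2-yl)octa-1,6-dien-3-yl]propanedioate
Conditions: [Ir(cod)Cl]2 (cat.), chiral BINOL-derived N-aryl phosphoramidite ligand (cat.), 1,5,7-triazabicyclo[4.4.0]dec-5-ene (cat.), NaN(SiMe3)2, ZnI2, THF, 20 °C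
Reagents that add atoms: none
Why: In this branched-selective iridium-catalysed asymmetric allylic alkylation the cyclometalated iridium–phosphoramidite complex ionises the (E)-carbonate and the zinc malonate should attack the fully substituted allyl terminus on the face left open by the ligand, which sets the quaternary stereocenter (S in 11, the same carbon that is R in the target); close precedent exists for malonates with alkyl-substituted trisubstituted (E)-allylic carbonates.

**Step 8**
Reactants: 11 dimethyl 2-[(3S,6E)-3,7-dimethyl-8-(4-methylfuran-2-yl)octa-1,6-dien-3-yl]propanedioate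
Product: 12 methyl (3R,6E)-3-ethenyl-3,7-dimethyl-8-(4-methylfuran-2-yl)oct-6-enoate
Conditions: LiCl, H2O, DMSO, 150 °C
Reagents that add atoms: none
Why: Krapcho dealkoxycarbonylation (chloride attack on a methyl ester, loss of CO2, protonation) runs under near-neutral conditions that the furan and the hydrogen-free quaternary center should tolerate.

**Step 9**
Reactants: 12 methyl (3R,6E)-3-ethenyl-3,7-dimethyl-8-(4-methylfuran-2-yl)oct-6-enoate
Product: 13 (3R,6E)-3-ethenyl-3,7-dimethyl-8-(4-methylfuran-2-yl)oct-6-enoic acid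
Conditions: LiOH·H2O, THF/MeOH/H2O, 45 °C; then dilute aq. HCl to pH 4, 0 °C
Reagents that add atoms: lithium hydroxide, [Li+].[OH-]
Why: Saponification of the methyl ester with hydroxide is mild enough for the skipped furan–alkene system, and the stereocenter has no acidic hydrogen.

**Step 10**
Reactants: 14 4-bromoresorcinol (4-bromobenzene-1,3-diol)
Product: 15 2-bromo-5-(triisopropylsilyloxy)phenol
Conditions: i-Pr3SiCl (1.0 equiv), imidazole, CH2Cl2, −20 to 0 °C
Reagents that add atoms: chlorotriisopropylsilane, CC(C)[Si](Cl)(C(C)C)C(C)C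
Why: Silylation with a bulky silyl chloride should select the hydroxyl remote from bromine on steric grounds, leaving the hydroxyl ortho to bromine free for the tether.

**Step 11**
Reactants: 13 (3R,6E)-3-ethenyl-3,7-dimethyl-8-(4-methylfuran-2-yl)oct-6-enoic acid; 15 2-bromo-5-(triisopropylsilyloxy)phenol
Product: 16 2-bromo-5-(triisopropylsilyloxy)phenyl (3R,6E)-3-ethenyl-3,7-dimethyl-8-(4-methylfuran-2-yl)oct-6-enoate
Conditions: DCC, DMAP (cat.), CH2Cl2, 0 °C to rt
Reagents that add atoms: none
Why: Steglich esterification through the acylpyridinium intermediate should acylate the only free phenol under neutral conditions that spare the furan.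

**Step 12**
Reactants: 16 2-bromo-5-(triisopropylsilyloxy)phenyl (3R,6E)-3-ethenyl-3,7-dimethyl-8-(4-methylfuran-2-yl)oct-6-enoate
Product: 18 (3R,6E)-3-ethenyl-1-[2-hydroxy-4-(triisopropylsilyloxy)phenyl]-3,7-dimethyl-8-(4-methylfuran-2-yl)oct-6-en-1-one, via aryllithium 17 (not isolated)
Conditions: t-BuLi (2 equiv), THF/Et2O/pentane, −95 to −78 °C; then AcOH
Reagents that add atoms: none
Why: Bromine–lithium exchange at −95 °C should convert 16 into aryllithium 17 faster than t-BuLi can add to or enolise the ester; the carbanion, held next to the ester oxygen, then adds to the carbonyl carbon to give a lithium 2H-benzoxet-2-olate that opens by C–O cleavage to the lithium phenoxide of 18, which the acetic acid quench protonates. The closest known reaction type is the anionic Fries rearrangement (1,3 O→C acyl shift) of ortho-haloaryl esters triggered by halogen–metal exchange. No ring of the product is closed; the only ring formed is the transient four-membered benzoxete, closed in a 4-exo-trig mode and reopened in the same step. No stereocenter is created, and the quaternary C3 carries no hydrogen and lies two bonds from the reacting carbonyl, so its configuration is untouched. The step needs chemoselectivity (exchange before carbonyl addition or α-deprotonation) and site selectivity (acyl delivery only to the carbon that bore bromine): the first is secured by the rate of aryl bromide exchange at low temperature and by the shielding of the C=O and α-CH2 groups by the neighbouring quaternary carbon, the second by the bromine placed ortho to the ester oxygen on ring B. The silyl ether keeps the para oxygen inert, and the tether oxygen is not discarded but becomes the ortho hydroxyl of the target.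

**Step 13**
Reactants: 18 (3R,6E)-3-ethenyl-1-[2-hydroxy-4-(triisopropylsilyloxy)phenyl]-3,7-dimethyl-8-(4-methylfuran-2-yl)oct-6-en-1-one
Product: 19 (3R,6E)-1-(2,4-dihydroxyphenyl)-3-ethenyl-3,7-dimethyl-8-(4-methylfuran-2-yl)oct-6-en-1-one
Conditions: Bu4NF, AcOH, THF, 0 °C
Reagents that add atoms: none
Why: Fluoride-mediated cleavage of the aryl silyl ether, buffered with acetic acid, should release the second phenol without touching the furan, the alkenes or the stereocenter.

**Compound list**
1 | geranyl acetate, (2E)-3,7-dimethylocta-2,6-dien-1-yl acetate | CC(C)=CCC/C(C)=C/COC(C)=O | starting material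
2 | (2E,6E)-8-hydroxy-3,7-dimethylocta-2,6-dien-1-yl acetate | OC/C(C)=C/CC/C(C)=C/COC(C)=O | intermediate
3 | (2E,6E)-8-bromo-3,7-dimethylocta-2,6-dien-1-yl acetate | BrC/C(C)=C/CC/C(C)=C/COC(C)=O | intermediate
4 | 3-methyl-2(5H)-furanone | CC1=CCOC1=O | starting material
5 | 3-methyl-2-(trimethylsilyloxy)furan | Cc1ccoc1O[Si](C)(C)C | intermediate
6 | (2E,6E)-3,7-dimethyl-8-(4-methyl-5-oxo-2,5-dihydrofuran-2-yl)octa-2,6-dien-1-yl acetate (racemic at the ring carbon) | CC1=CC(C/C(C)=C/CC/C(C)=C/COC(C)=O)OC1=O | intermediate
7 | lactol, 5-[(2E,6E)-8-hydroxy-2,6-dimethylocta-2,6-dien-1-yl]-3-methyl-2,5-dihydrofuran-2-ol (not isolated) | CC1=CC(C/C(C)=C/CC/C(C)=C/CO)OC1O | intermediate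
8 | (2E,6E)-3,7-dimethyl-8-(4-methylfuran-2-yl)octa-2,6-dien-1-ol | Cc1coc(C/C(C)=C/CC/C(C)=C/CO)c1 | intermediate
9 | (2E,6E)-3,7-dimethyl-8-(4-methylfuran-2-yl)octa-2,6-dien-1-yl methyl carbonate | Cc1coc(C/C(C)=C/CC/C(C)=C/COC(=O)OC)c1 | intermediate
10 | dimethyl malonate | COC(=O)CC(=O)OC | starting material
11 | dimethyl 2-[(3S,6E)-3,7-dimethyl-8-(4-methylfuran-2-yl)octa-1,6-dien-3-yl]propanedioate | C=C[C@](C)(CC/C=C(\C)Cc1cc(C)co1)C(C(=O)OC)C(=O)OC | intermediate
12 | methyl (3R,6E)-3-ethenyl-3,7-dimethyl-8-(4-methylfuran-2-yl)oct-6-enoate | C=C[C@](C)(CC/C=C(\C)Cc1cc(C)co1)CC(=O)OC | intermediate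
13 | (3R,6E)-3-ethenyl-3,7-dimethyl-8-(4-methylfuran-2-yl)oct-6-enoic acid | C=C[C@](C)(CC/C=C(\C)Cc1cc(C)co1)CC(=O)O | intermediate
14 | 4-bromoresorcinol (4-bromobenzene-1,3-diol) | Oc1ccc(Br)c(O)c1 | starting material
15 | 2-bromo-5-(triisopropylsilyloxy)phenol | Oc1cc(O[Si](C(C)C)(C(C)C)C(C)C)ccc1Br | intermediate
16 | 2-bromo-5-(triisopropylsilyloxy)phenyl (3R,6E)-3-ethenyl-3,7-dimethyl-8-(4-methylfuran-2-yl)oct-6-enoate | C=C[C@](C)(CC/C=C(\C)Cc1cc(C)co1)CC(=O)Oc1cc(O[Si](C(C)C)(C(C)C)C(C)C)ccc1Br | intermediate
17 | aryllithium, 2-lithio-5-(triisopropylsilyloxy)phenyl (3R,6E)-3-ethenyl-3,7-dimethyl-8-(4-methylfuran-2-yl)oct-6-enoate (not isolated) | C=C[C@](C)(CC/C=C(\C)Cc1cc(C)co1)CC(=O)Oc1cc(O[Si](C(C)C)(C(C)C)C(C)C)ccc1[Li] | intermediate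
18 | (3R,6E)-3-ethenyl-1-[2-hydroxy-4-(triisopropylsilyloxy)phenyl]-3,7-dimethyl-8-(4-methylfuran-2-yl)oct-6-en-1-one | C=C[C@](C)(CC/C=C(\C)Cc1cc(C)co1)CC(=O)c1ccc(O[Si](C(C)C)(C(C)C)C(C)C)cc1O | intermediate
19 | (3R,6E)-1-(2,4-dihydroxyphenyl)-3-ethenyl-3,7-dimethyl-8-(4-methylfuran-2-yl)oct-6-en-1-one | C=C[C@](C)(CC/C=C(\C)Cc1cc(C)co1)CC(=O)c1ccc(O)cc1O | target

**Step count**
Total: 13 steps. Longest linear sequence: 11 steps (1, 2, 4, 5, 6, 7, 8, 9, 11, 12, 13) from geranyl acetate.

**Steps most likely to fail**

Step 7. The two substituents at the substituted allyl terminus (methyl and a homoallylic chain) differ little, so facial discrimination may be poor, and syn/anti isomerisation of the allyl–iridium intermediate or attack at the primary terminus may erode enantiomeric purity and branched selectivity. The fallback sets out from 8. Johnson–Claisen rearrangement with trimethyl orthoacetate and catalytic propionic acid at about 110 °C should give racemic methyl (6E)-3-ethenyl-3,7-dimethyl-8-(4-methylfuran-2-yl)oct-6-enoate F1. Preparative chromatography on a chiral stationary phase would then separate 12 from its enantiomer methyl (3S,6E)-3-ethenyl-3,7-dimethyl-8-(4-methylfuran-2-yl)oct-6-enoate F2, which is set aside. The route comes back at 12.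

Step 12. The alkyllithium may add to the aryl ester carbonyl before exchange, or the aryllithium may take a proton from the α-methylene, after which the ester enolate loses phenoxide as a ketene. The fallback sets out from 12 and joins the fragments intermolecularly. N,O-Dimethylhydroxylamine hydrochloride and i-PrMgCl in THF at −20 °C should give the Weinreb amide (3R,6E)-3-ethenyl-N-methoxy-N,3,7-trimethyl-8-(4-methylfuran-2-yl)oct-6-enamide F3. Exhaustive silylation of 14 (i-Pr3SiCl, imidazole, DMF) gives 4-bromo-1,3-bis(triisopropylsilyloxy)benzene F4, which on bromine–lithium exchange (t-BuLi, THF, −78 °C) becomes 2,4-bis(triisopropylsilyloxy)phenyllithium F5. Addition of the aryllithium to the amide stops at the chelated tetrahedral adduct and should give on work-up (3R,6E)-1-[2,4-bis(triisopropylsilyloxy)phenyl]-3-ethenyl-3,7-dimethyl-8-(4-methylfuran-2-yl)oct-6-en-1-one F6. Bu4NF/AcOH then removes both silyl groups, and the route comes back at 19.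

Step 4. The silver-generated allyl cation may be captured at its secondary terminus or lose the C6=C7 geometry, and the silyloxyfuran may react through C3 instead of C5. The fallback sets out from 3 and replaces the cationic alkylation by a cross-coupling. Iridium-catalysed C–H borylation of commercial 3-methylfuran ([Ir(OMe)(cod)]2, 4,4'-di-tert-butyl-2,2'-bipyridine, bis(pinacolato)diboron, hexane, rt) is steered by sterics to the ring carbon remote from the methyl group and should give 4,4,5,5-tetramethyl-2-(4-methylfuran-2-yl)-1,3,2-dioxaborolane F7, from which the minor regioisomer is removed. Suzuki–Miyaura coupling with 3 (Pd(PPh3)4, K2CO3, THF/H2O, 40 °C) should join the furan to the primary allyl terminus with retention of alkene geometry and give (2E,6E)-3,7-dimethyl-8-(4-methylfuran-2-yl)octa-2,6-dien-1-yl acetate F8. K2CO3 in MeOH removes the acetate, and the route comes back at 8, bypassing 5, 6 and 7.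

**Further compounds**
F1 | step 7 | racemic methyl (6E)-3-ethenyl-3,7-dimethyl-8-(4-methylfuran-2-yl)oct-6-enoate | C=CC(C)(CC/C=C(\C)Cc1cc(C)co1)CC(=O)OC
F2 | step 7 | methyl (3S,6E)-3-ethenyl-3,7-dimethyl-8-(4-methylfuran-2-yl)oct-6-enoate | C=C[C@@](C)(CC/C=C(\C)Cc1cc(C)co1)CC(=O)OC
F3 | step 12 | (3R,6E)-3-ethenyl-N-methoxy-N,3,7-trimethyl-8-(4-methylfuran-2-yl)oct-6-enamide | C=C[C@](C)(CC/C=C(\C)Cc1cc(C)co1)CC(=O)N(C)OC
F4 | step 12 | 4-bromo-1,3-bis(triisopropylsilyloxy)benzene | Brc1ccc(O[Si](C(C)C)(C(C)C)C(C)C)cc1O[Si](C(C)C)(C(C)C)C(C)C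
F5 | step 12 | 2,4-bis(triisopropylsilyloxy)phenyllithium | [Li]c1ccc(O[Si](C(C)C)(C(C)C)C(C)C)cc1O[Si](C(C)C)(C(C)C)C(C)C
F6 | step 12 | (3R,6E)-1-[2,4-bis(triisopropylsilyloxy)phenyl]-3-ethenyl-3,7-dimethyl-8-(4-methylfuran-2-yl)oct-6-en-1-one | C=C[C@](C)(CC/C=C(\C)Cc1cc(C)co1)CC(=O)c1ccc(O[Si](C(C)C)(C(C)C)C(C)C)cc1O[Si](C(C)C)(C(C)C)C(C)C
F7 | step 4 | 4,4,5,5-tetramethyl-2-(4-methylfuran-2-yl)-1,3,2-dioxaborolane | Cc1coc(B2OC(C)(C)C(C)(C)O2)c1
F8 | step 4 | (2E,6E)-3,7-dimethyl-8-(4-methylfuran-2-yl)octa-2,6-dien-1-yl acetate | Cc1coc(C/C(C)=C/CC/C(C)=C/COC(C)=O)c1
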